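**Plan**

1. Chromene numbering is used (O1, C2, C3, C4, C4a, C5–C8, C8a); ring A is the chromene benzene ring, ring B the pyran, ring C the 4-methoxyphenyl ring.
2. Retrosynthesis cuts, in order: the C3=C4 alkene of ring B (ring-closing metathesis), the O1–C2 ether bond (palladium-catalysed tert-allylation), the C4–C4a bond (vinyl cross-coupling at an iodide), the second benzil carbonyl (methylene oxidation) and the ring A–carbonyl bond (Friedel–Crafts acylation).
3. Enabling feature: C3=C4 of ring B lies between arene carbon C4a and the quaternary C2, with O1 on the adjacent C8a. Ring B therefore maps onto a C4a vinyl group and a 1,1-dimethylallyl ether on the C8a oxygen, whose ortho (C4a, C8) and para (C6) positions are all substituted.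
4. Forward: isovanillin gives 4-methoxyresorcinol (ring A), which is acylated with 4-methoxyphenylacetic acid (ring C) and oxidised to the benzil. Iodination between the hydroxyls, vinylation and O-alkylation of the non-chelated hydroxyl follow, and ring B closes last.
5. Stereochemistry: the target has no stereocentre; the cis geometry of C3=C4 is imposed by the six-membered ring.

Key step: step 8

Remark: the 2-hydroxybenzils 6, 7, 9, 13 and 14 are assumed to react from the open, chelated dione form drawn in the target; any five-membered hemiketal tautomer is taken to be in reversible equilibrium with it.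

**Step 1**
Reactants: 1 isovanillin (3-hydroxy-4-methoxybenzaldehyde)
Product: 3 4-methoxybenzene-1,3-diol (4-methoxyresorcinol), via 3-hydroxy-4-methoxyphenyl formate 2 (not isolated)
Conditions: mCPBA (1.3 equiv), CH2Cl2, 0 °C to rt; then MeOH, cat. HCl, rt
Reagents that add atoms: mCPBA (3-chloroperoxybenzoic acid), O=C(OO)c1cccc(Cl)c1
Why: Baeyer–Villiger (Dakin-type) oxidation, in which the electron-rich para-methoxyaryl group of the Criegee adduct migrates in preference to hydrogen and the aryl formate is then cleaved by acid-catalysed transesterification.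

**Step 2**
Reactants: 3 4-methoxybenzene-1,3-diol; 4 4-methoxyphenylacetic acid
Product: 5 1-(2,4-dihydroxy-5-methoxyphenyl)-2-(4-methoxyphenyl)ethan-1-one
Conditions: BF3·OEt2 (as solvent), 85 °C; then aq NaOAc
Reagents that add atoms: none
Why: Friedel–Crafts (Nencki-type) C-acylation by the BF3-activated acid at C6 of the resorcinol, ortho to one hydroxyl and para to the other, with difluoroboron chelation of the new ortho-hydroxy ketone preventing a second acylation.

**Step 3**
Reactants: 5 1-(2,4-dihydroxy-5-methoxyphenyl)-2-(4-methoxyphenyl)ethan-1-one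
Product: 6 1-(2,4-dihydroxy-5-methoxyphenyl)-2-(4-methoxyphenyl)ethane-1,2-dione
Conditions: SeO2 (1.5 equiv), 1,4-dioxane/H2O (20:1), reflux
Reagents that add atoms: selenium dioxide, O=[Se]=O
Why: Riley oxidation of the methylene that is both benzylic and alpha to the ketone, proceeding through the enol and a selenium ester and stopping at the 1,2-diketone because no enolisable hydrogen remains.

**Step 4**
Reactants: 6 1-(2,4-dihydroxy-5-methoxyphenyl)-2-(4-methoxyphenyl)ethane-1,2-dione
Product: 7 1-(2,4-dihydroxy-3-iodo-5-methoxyphenyl)-2-(4-methoxyphenyl)ethane-1,2-dione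
Conditions: NIS (1.05 equiv), TsOH·H2O (10 mol %), MeCN, 0 °C to rt, dark
Reagents that add atoms: N-iodosuccinimide, O=C1CCC(=O)N1I
Why: Electrophilic aromatic iodination at the one carbon ortho to both hydroxyls, the remaining ring A position being deactivated by the adjacent acyl group and ring C by its own carbonyl.

**Step 5**
Reactants: 7 1-(2,4-dihydroxy-3-iodo-5-methoxyphenyl)-2-(4-methoxyphenyl)ethane-1,2-dione; 8 potassium vinyltrifluoroborate
Product: 9 1-(2,4-dihydroxy-5-methoxy-3-vinylphenyl)-2-(4-methoxyphenyl)ethane-1,2-dione
Conditions: PdCl2(dppf)·CH2Cl2 (5 mol %), Cs2CO3 (4 equiv), degassed THF/H2O (9:1), 75 °C; aq NH4Cl work-up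
Reagents that add atoms: none
Why: Suzuki–Miyaura coupling (oxidative addition of zerovalent palladium into the C–I bond, vinyl transfer from the slowly hydrolysed trifluoroborate, reductive elimination), a reaction type that tolerates free phenols and non-enolisable benzils under aqueous carbonate.

**Step 6**
Reactants: 10 2-methylbut-3-en-2-ol
Product: 12 methyl (2-methylbut-3-en-2-yl) carbonate, via lithium 2-methylbut-3-en-2-olate 11 (not isolated)
Conditions: n-BuLi (1.05 equiv), THF, −78 to 0 °C; then ClCO2Me (1.1 equiv), 0 °C to rt
Reagents that add atoms: methyl chloroformate, COC(=O)Cl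
Why: O-acylation of a preformed tertiary lithium alkoxide by a chloroformate, the standard route to tertiary allylic carbonates that are too hindered for amine-mediated acylation.

**Step 7**
Reactants: 9 1-(2,4-dihydroxy-5-methoxy-3-vinylphenyl)-2-(4-methoxyphenyl)ethane-1,2-dione; 12 methyl (2-methylbut-3-en-2-yl) carbonate (1.3 equiv)
Product: 13 1-[2-hydroxy-5-methoxy-4-(2-methylbut-3-en-2-yloxy)-3-vinylphenyl]-2-(4-methoxyphenyl)ethane-1,2-dione
Conditions: Pd(PPh3)4 (5 mol %), THF, 0 °C to rt, stopped at full conversion of 9; chromatography on Et3N-deactivated silica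
Reagents that add atoms: none
Why: Tsuji–Trost decarboxylative O-allylation, in which zerovalent palladium ionises the carbonate to a 1,1-dimethyl-π-allyl complex, the released methoxide deprotonates the more acidic non-chelated hydroxyl para to the carbonyl, and that phenoxide attacks the more substituted allyl terminus under kinetic control, C-allylation being excluded because every ortho and para position is substituted.

**Step 8**
Reactants: 13 1-[2-hydroxy-5-methoxy-4-(2-methylbut-3-en-2-yloxy)-3-vinylphenyl]-2-(4-methoxyphenyl)ethane-1,2-dione
Product: 14 dielsianone, 1-(5-hydroxy-8-methoxy-2,2-dimethyl-2H-chromen-6-yl)-2-(4-methoxyphenyl)ethane-1,2-dione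
Conditions: second-generation Grubbs catalyst (H2IMes)(PCy3)Cl2Ru=CHPh (5–10 mol %), degassed CH2Cl2 (0.005 M), 40 °C, argon sparge
Reagents that add atoms: none
Why: Ring-closing olefin metathesis, in which the ruthenium benzylidene exchanges onto the less hindered C4a vinyl group, and [2+2] cycloaddition of the resulting arylalkylidene with the CH=CH2 of the 1,1-dimethylallyl ether followed by cycloreversion of the ruthenacyclobutane forms C3=C4 and expels ethylene. The closest known reaction type is the ring-closing metathesis of 2-vinylaryl allyl ethers to 2H-chromenes with ruthenium alkylidenes. Ring B closes as a six-membered ring by joining C3 to C4, the two alkenes being held close by the ortho relationship across C4a–C8a and by the gem-dimethyl group at C2. No stereocentre is formed, and the ring size allows only the cis alkene. The step needs chemoselectivity over Claisen rearrangement and ionisation of the tertiary allyl aryl ether, which the neutral conditions at 40 °C and the substituted ortho (C4a, C8) and para (C6) positions of the ether should secure. The chelated C5 hydroxyl and the non-enolisable diketone are poor ligands for ruthenium, and removal of ethylene makes the closure irreversible.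

**Compound list**

1 | isovanillin (3-hydroxy-4-methoxybenzaldehyde) | COc1ccc(C=O)cc1O | starting material
2 | 3-hydroxy-4-methoxyphenyl formate | COc1ccc(OC=O)cc1O | intermediate
3 | 4-methoxybenzene-1,3-diol | COc1ccc(O)cc1O | intermediate
4 | 4-methoxyphenylacetic acid | COc1ccc(CC(=O)O)cc1 | starting material
5 | 1-(2,4-dihydroxy-5-methoxyphenyl)-2-(4-methoxyphenyl)ethan-1-one | COc1ccc(CC(=O)c2cc(OC)c(O)cc2O)cc1 | intermediate
6 | 1-(2,4-dihydroxy-5-methoxyphenyl)-2-(4-methoxyphenyl)ethane-1,2-dione | COc1ccc(C(=O)C(=O)c2cc(OC)c(O)cc2O)cc1 | intermediate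
7 | 1-(2,4-dihydroxy-3-iodo-5-methoxyphenyl)-2-(4-methoxyphenyl)ethane-1,2-dione | COc1ccc(C(=O)C(=O)c2cc(OC)c(O)c(I)c2O)cc1 | intermediate
8 | potassium vinyltrifluoroborate | C=C[B-](F)(F)F.[K+] | starting material
9 | 1-(2,4-dihydroxy-5-methoxy-3-vinylphenyl)-2-(4-methoxyphenyl)ethane-1,2-dione | COc1ccc(C(=O)C(=O)c2cc(OC)c(O)c(C=C)c2O)cc1 | intermediate
10 | 2-methylbut-3-en-2-ol | CC(C)(O)C=C | starting material
11 | lithium 2-methylbut-3-en-2-olate | CC(C)([O-])C=C.[Li+] | intermediate
12 | methyl (2-methylbut-3-en-2-yl) carbonate | COC(=O)OC(C)(C)C=C | intermediate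
13 | 1-[2-hydroxy-5-methoxy-4-(2-methylbut-3-en-2-yloxy)-3-vinylphenyl]-2-(4-methoxyphenyl)ethane-1,2-dione | COc1ccc(C(=O)C(=O)c2cc(OC)c(OC(C)(C)C=C)c(C=C)c2O)cc1 | intermediate
14 | dielsianone, 1-(5-hydroxy-8-methoxy-2,2-dimethyl-2H-chromen-6-yl)-2-(4-methoxyphenyl)ethane-1,2-dione | COc1ccc(C(=O)C(=O)c2cc(OC)c3c(c2O)C=CC(C)(C)O3)cc1 | target

**Step count**

Total step count: 8. Longest linear sequence: 7 steps (steps 1, 2, 3, 4, 5, 7, 8 from isovanillin); step 6 is a one-step side branch.

**Steps most likely to fail**

Step 7. The hydroxyl to be alkylated is flanked by the vinyl group and the methoxyl, so attack on the π-allyl complex may be slow. Prolonged exposure to zerovalent palladium may then re-ionise the tertiary ether and drain it to the linear prenyl ether, or the chelated hydroxyl may be alkylated as well. The fallback sets out from 9 and comes back at 13. Copper-catalysed propargylation of the more acidic hydroxyl with 3-chloro-3-methylbut-1-yne (CuCl2·2H2O cat., DBU, MeCN, 0 °C) should give 1-[2-hydroxy-5-methoxy-4-(2-methylbut-3-yn-2-yloxy)-3-vinylphenyl]-2-(4-methoxyphenyl)ethane-1,2-dione F1. Semihydrogenation of the alkyne (H2, 1 atm, Lindlar catalyst Pd/CaCO3 poisoned with Pb(OAc)2, quinoline, EtOAc, rt, stopped after one equivalent) should then give 13, the terminal alkyne being reduced ahead of the styrene.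

Step 5. Under aqueous carbonate the substrate is a doubly deprotonated, electron-rich iodide, so oxidative addition may be slow and protodeiodination may compete; the 1,2-diketone may also be degraded by base. The fallback sets out from 7 and comes back at 9. It is a base-free Stille coupling with tributyl(vinyl)stannane (Pd(PPh3)4, toluene, 90 °C), in which the neutral phenol form of the iodide reacts and the diketone never meets hydroxide; no new compound arises on this detour (F0).

Step 3. The free, electron-rich hydroxyarene may be over-oxidised or may take up selenium instead of undergoing clean methylene oxidation. The fallback sets out from 5 and comes back at 6. Acetylation of both hydroxyls (Ac2O, pyridine, cat. DMAP, CH2Cl2, 0 °C to rt) should give 4-methoxy-6-[2-(4-methoxyphenyl)acetyl]-1,3-phenylene diacetate F2. Riley oxidation of this deactivated substrate (SeO2, 1,4-dioxane, reflux) should give 4-methoxy-6-[2-(4-methoxyphenyl)-2-oxoacetyl]-1,3-phenylene diacetate F3, and methanolysis of both acetates (K2CO3, MeOH, 0 °C) should then give 6.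

**Further compounds**

F1 | step 7 | 1-[2-hydroxy-5-methoxy-4-(2-methylbut-3-yn-2-yloxy)-3-vinylphenyl]-2-(4-methoxyphenyl)ethane-1,2-dione | COc1ccc(C(=O)C(=O)c2cc(OC)c(OC(C)(C)C#C)c(C=C)c2O)cc1
F0 | step 5 | none | none
F2 | step 3 | 4-methoxy-6-[2-(4-methoxyphenyl)acetyl]-1,3-phenylene diacetate | COc1ccc(CC(=O)c2cc(OC)c(OC(C)=O)cc2OC(C)=O)cc1
F3 | step 3 | 4-methoxy-6-[2-(4-methoxyphenyl)-2-oxoacetyl]-1,3-phenylene diacetate | COc1ccc(C(=O)C(=O)c2cc(OC)c(OC(C)=O)cc2OC(C)=O)cc1
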